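Convention and assumption: locants C1–C20 are those of the target's cladiellane skeleton (C1/C10 ring fusion, C2–O–C6 ether, C3 ester carbinol, C7 carbinol, C9 ketone, C11=C20, C14–C15(C16)–C17–OH). Compounds 1, 3 and 7 are assumed to be bought enantiopure.

**Retrosynthetic overview**
- The target comes from an isoxazoline by N–O cleavage, regioselective dehydration (C11=C20) and desilylation. The isoxazoline is made by an intramolecular nitrile oxide–alkene cycloaddition that forms C9–C10 and closes the medium ring last.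
- The nitrile oxide precursor comes from a 2,6-cis 6-acetyl oxane: a chelation-controlled aldol sets C7 and adds C8–C9, and hydrogenation of a 1,1-disubstituted alkene sets C15.
- The oxane comes from an anti-aldol (C1–C2) between a carvone-derived enone and a linalool-derived aldehyde–acetal, then oxocarbenium alkynylation at C6. The carvone carbonyl is removed with alkene transposition to C10=C11.
- Bought stereocentres: (S)-carvone (C14), (R)-linalool (C3), (S)-2-hydroxybutanoic acid (side chain); all others are substrate-controlled.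
- Ring order: cyclohexane (bought), then oxane, then the eight-membered oxacycle (ten-membered carbocycle) together with the isoxazoline, which is then opened.

**Route**

Step 1
Reactants: 1 (S)-2-hydroxybutanoic acid
Product: 2 (S)-2-(butanoyloxy)butanoic acid
Conditions: n-PrCOCl, pyridine, CH2Cl2, 0 → 23 °C; aq. HCl
Reagents that add atoms: butanoyl chloride CCCC(=O)Cl
Why: O-acylation of the α-hydroxy acid leaves the bought stereocentre untouched.

Step 2
Reactants: 2 (S)-2-(butanoyloxy)butanoic acid, 3 (R)-linalool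
Product: 5 (3R)-3,7-dimethylocta-1,6-dien-3-yl (2S)-2-(butanoyloxy)butanoate, via acid chloride 4 (not isolated)
Conditions: (COCl)2, DMF (cat.), CH2Cl2, 0 → 23 °C; then 3, DMAP, pyridine, CH2Cl2, 0 → 40 °C
Reagents that add atoms: none
Why: DMAP-catalysed acylation of the tertiary allylic alcohol occurs at oxygen without ionising C3, so both bought stereocentres are carried over and the final ester is in place from the start.

Step 3
Reactants: 5 (3R)-3,7-dimethylocta-1,6-dien-3-yl (2S)-2-(butanoyloxy)butanoate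
Product: 6 (2R)-6,6-dimethoxy-2-methyl-1-oxohexan-2-yl (2S)-2-(butanoyloxy)butanoate
Conditions: O3, CH2Cl2/MeOH, −78 °C; TsOH·H2O, 23 °C; NaHCO3; Me2S
Reagents that add atoms: ozone [O-][O+]=O; methanol CO
Why: Ozonolysis (1,3-dipolar cycloaddition and cycloreversion) cleaves both alkenes, and under TsOH in methanol only the unhindered C6 aldehyde is acetalised while the neopentylic α-acyloxy C2 aldehyde stays free (Schreiber-type terminus differentiation).

Step 4
Reactants: 7 (S)-carvone
Product: 8 (5S)-5-(3-hydroxyprop-1-en-2-yl)-2-methylcyclohex-2-en-1-one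
Conditions: SeO2 (cat.), t-BuOOH, CH2Cl2, 23 °C
Reagents that add atoms: tert-butyl hydroperoxide CC(C)(C)OO
Why: SeO2 allylic oxidation (ene reaction then 2,3-sigmatropic shift) hydroxylates the methyl of the electron-rich isopropenyl group and spares the deactivated enone, which puts the C17 oxygen in place.

Step 5
Reactants: 8 (5S)-5-(3-hydroxyprop-1-en-2-yl)-2-methylcyclohex-2-en-1-one
Product: 9 (5S)-5-[3-(tert-butyldimethylsilyloxy)prop-1-en-2-yl]-2-methylcyclohex-2-en-1-one
Conditions: TBSCl, imidazole, CH2Cl2, 23 °C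
Reagents that add atoms: tert-butyldimethylsilyl chloride CC(C)(C)[Si](C)(C)Cl
Why: Standard silylation of the primary allylic alcohol.

Step 6
Reactants: 9 (5S)-5-[3-(tert-butyldimethylsilyloxy)prop-1-en-2-yl]-2-methylcyclohex-2-en-1-one, 6 (2R)-6,6-dimethoxy-2-methyl-1-oxohexan-2-yl (2S)-2-(butanoyloxy)butanoate
Product: 11 anti-aldol adduct (β-hydroxy enone; C1–C2 bond), via boron enolate 10 (not isolated)
Conditions: (c-C6H11)2BCl, Et3N, Et2O, −78 → 0 °C; 6, −78 → −20 °C; H2O2, MeOH, pH 7 buffer, 0 °C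
Reagents that add atoms: none
Why: Boron aldol addition in which the cyclic (E)-enolate reacts through a Zimmerman–Traxler chair to give the anti aldol (C2 relative to C1) on the enolate face opposite the C14 substituent (C1 trans to C14); the aldehyde, with methyl and CH2 of similar size at C3, exerts little bias of its own.

Step 7
Reactants: 11 anti-aldol adduct
Product: 13 6-ethynyl oxane enone (C6 epimers; mainly 2,6-trans), via cyclic methyl acetal 12 (not isolated)
Conditions: PPTS, CH2Cl2, 23 °C; then K[HC≡CBF3], BF3·OEt2, MeCN, −40 → 0 °C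
Reagents that add atoms: potassium ethynyltrifluoroborate C#C[B-](F)(F)F.[K+]
Why: Transacetalisation closes the oxane through the C2 hydroxyl, and BF3-promoted ionisation to the cyclic oxocarbenium ion with alkynyl transfer from boron (C-glycosylation type) forms C6–C7; the C6 configuration is corrected in step 9.

Step 8
Reactants: 13 6-ethynyl oxane enone
Product: 15 6-ethynyl oxane with the C10=C11 alkene (ketone removed), via tosylhydrazone 14 (not isolated)
Conditions: TsNHNH2, PPTS (cat.), THF, 55 °C; then catecholborane, CHCl3, 0 °C; NaOAc·3H2O, 60 °C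
Reagents that add atoms: none
Why: Kabalka reduction of the α,β-unsaturated tosylhydrazone gives an allylic diazene that loses N2 in a 1,5-sigmatropic hydrogen shift (retro-ene), which removes the carbonyl and moves the alkene to C10=C11 without touching a stereocentre.

Step 9
Reactants: 15 6-ethynyl oxane with the C10=C11 alkene
Product: 17 2,6-cis 6-acetyl oxane, via 2,6-trans ketone 16 (not isolated)
Conditions: Ph3PAuCl (3 mol%), AgOTf (3 mol%), 1,4-dioxane/H2O, 60 °C; then DBU (0.1 equiv), CH2Cl2, 23 °C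
Reagents that add atoms: water O
Why: Gold-catalysed Markovnikov hydration of the terminal alkyne gives the methyl ketone, and base equilibration of the α-alkoxy ketone centre C6 converges on the diequatorial 2,6-cis oxane (thermodynamic control by C2).

Step 10
Reactants: 17 2,6-cis 6-acetyl oxane
Product: 18 (15R)-dihydro compound with the C14 1-(silyloxy)propan-2-yl side chain
Conditions: H2 (4 atm), RhCl(PPh3)3 (10 mol%), benzene, 23 °C
Reagents that add atoms: none
Why: Homogeneous hydrogenation reduces only the 1,1-disubstituted alkene, and with C14–H eclipsing the C=C bond the catalyst adds to the face away from the bulky C1 substituent, which is predicted to give 15R (1,2-induction, the sense opposite to hydroboration of an isopropenyl group).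

Step 11
Reactants: 18 (15R)-dihydro methyl ketone
Product: 19 β-hydroxy thioester with the (7R) tertiary alcohol
Conditions: TiCl4, CH2Cl2, −78 °C; CH2=C(SEt)OSiMe3; aq. NaHCO3
Reagents that add atoms: 1-(ethylsulfanyl)-1-(trimethylsilyloxy)ethene C=C(SCC)O[Si](C)(C)C
Why: Chelation-controlled Mukaiyama aldol addition in which TiCl4 bridges the ring oxygen and the ketone oxygen and the ketene thioacetal attacks from the C6–H side (Cram chelate), setting 7R and adding C8–C9.

Step 12
Reactants: 19 β-hydroxy thioester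
Product: 20 7-O-triethylsilyl thioester
Conditions: TESOTf, 2,6-lutidine, CH2Cl2, −78 → 0 °C
Reagents that add atoms: triethylsilyl trifluoromethanesulfonate CC[Si](CC)(CC)OS(=O)(=O)C(F)(F)F
Why: Silylation of the tertiary alcohol so that only the C11 hydroxyl is free in step 17.

Step 13
Reactants: 20 7-O-triethylsilyl thioester
Product: 21 C9 aldehyde
Conditions: Et3SiH, Pd/C (10%), acetone, 23 °C
Reagents that add atoms: none
Why: Fukuyama reduction converts the thioester to the aldehyde without touching the other esters or the trisubstituted alkene.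

Step 14
Reactants: 21 C9 aldehyde
Product: 22 C9 aldoxime
Conditions: NH2OH·HCl, NaOAc, EtOH, 23 °C
Reagents that add atoms: hydroxylamine hydrochloride NO.Cl
Why: Oxime condensation at the only aldehyde.

Step 15
Reactants: 22 C9 aldoxime
Product: 24 isoxazoline (C9–C10 and O–C11 bonds; medium ring closed), via nitrile oxide 23 (not isolated)
Conditions: aq. NaOCl, CH2Cl2, 0 → 23 °C, slow addition, 0.002 M
Reagents that add atoms: none
Why: Intramolecular nitrile oxide–alkene 1,3-dipolar cycloaddition in which carbon bonds to the less substituted C10 and oxygen to C11 (electronic and tether preference agree), closing the eight-membered oxacycle; suprafacial addition by axial attack at C10 on the face carrying the C1–C2 tether sets C10 cis to C2.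

Step 16
Reactants: 24 isoxazoline
Product: 25 β-hydroxy ketone (C9 ketone; C11 tertiary alcohol)
Conditions: H2 (1 atm), Raney Ni, B(OH)3, MeOH/H2O, 23 °C
Reagents that add atoms: water O
Why: Hydrogenolysis of the N–O bond and hydrolysis of the resulting imine (Curran conditions) unmask the aldol without epimerising C10.

Step 17
Reactants: 25 β-hydroxy ketone
Product: 26 bis-silyl ether of the target (C9 ketone; C11=CH2)
Conditions: SOCl2, pyridine, CH2Cl2, −30 → 0 °C
Reagents that add atoms: none
Why: E2 dehydration of the chlorosulfite, where the equatorial C11–O bond has an antiperiplanar hydrogen only on the methyl group and is nearly orthogonal to the C9 enol π system, so the exocyclic alkene should form and not the conjugated enone.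

Step 18
Reactants: 26 bis-silyl ether of the target
Product: 27 CNP0291223.2
Conditions: HF·pyridine, pyridine/THF, 0 → 23 °C
Reagents that add atoms: none
Why: Fluoride desilylation frees the C7 and C17 hydroxyls and leaves the esters and the β,γ-unsaturated ketone alone.

**Compound list**

1 | (S)-2-hydroxybutanoic acid | CC[C@H](O)C(=O)O | starting material
2 | (S)-2-(butanoyloxy)butanoic acid | OC(=O)[C@H](CC)OC(=O)CCC | intermediate
3 | (R)-linalool; (3R)-3,7-dimethylocta-1,6-dien-3-ol | C=C[C@](C)(O)CCC=C(C)C | starting material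
4 | (S)-2-(butanoyloxy)butanoyl chloride | ClC(=O)[C@H](CC)OC(=O)CCC | intermediate
5 | (3R)-3,7-dimethylocta-1,6-dien-3-yl (2S)-2-(butanoyloxy)butanoate | C=C[C@](C)(OC(=O)[C@H](CC)OC(=O)CCC)CCC=C(C)C | intermediate
6 | (2R)-6,6-dimethoxy-2-methyl-1-oxohexan-2-yl (2S)-2-(butanoyloxy)butanoate | O=C[C@](C)(OC(=O)[C@H](CC)OC(=O)CCC)CCC(OC)OC | intermediate
7 | (S)-carvone; (5S)-2-methyl-5-(prop-1-en-2-yl)cyclohex-2-en-1-one | CC1=CC[C@@H](CC1=O)C(C)=C | starting material
8 | (5S)-5-(3-hydroxyprop-1-en-2-yl)-2-methylcyclohex-2-en-1-one | CC1=CC[C@@H](CC1=O)C(=C)CO | intermediate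
9 | (5S)-5-[3-(tert-butyldimethylsilyloxy)prop-1-en-2-yl]-2-methylcyclohex-2-en-1-one | CC1=CC[C@@H](CC1=O)C(=C)CO[Si](C)(C)C(C)(C)C | intermediate
10 | dicyclohexylboron cross-conjugated dienolate of 9 | CC1=CC[C@H](C(=C)CO[Si](C)(C)C(C)(C)C)C=C1OB(C1CCCCC1)C1CCCCC1 | intermediate
11 | anti-aldol adduct; (5S,6S)-5-[3-(tert-butyldimethylsilyloxy)prop-1-en-2-yl]-6-[(1R,2R)-2-{[(2S)-2-(butanoyloxy)butanoyl]oxy}-1-hydroxy-6,6-dimethoxy-2-methylhexyl]-2-methylcyclohex-2-en-1-one | CC1=CC[C@H](C(=C)CO[Si](C)(C)C(C)(C)C)[C@@H]([C@@H](O)[C@](C)(OC(=O)[C@H](CC)OC(=O)CCC)CCC(OC)OC)C1=O | intermediate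
12 | cyclic methyl acetal; 11 closed between the C2 oxygen and C6 (6-methoxyoxane; C6 epimers) | CC1=CC[C@H](C(=C)CO[Si](C)(C)C(C)(C)C)[C@@H]([C@H]2OC(OC)CC[C@@]2(C)OC(=O)[C@H](CC)OC(=O)CCC)C1=O | intermediate
13 | 6-ethynyl oxane enone (C6 epimers; mainly 2,6-trans; C1, C2, C3, C14 as in 27) | CC1=CC[C@H](C(=C)CO[Si](C)(C)C(C)(C)C)[C@@H]([C@H]2OC(C#C)CC[C@@]2(C)OC(=O)[C@H](CC)OC(=O)CCC)C1=O | intermediate
14 | 4-methylbenzenesulfonylhydrazone of 13 at the ring ketone | CC1=CC[C@H](C(=C)CO[Si](C)(C)C(C)(C)C)[C@@H]([C@H]2OC(C#C)CC[C@@]2(C)OC(=O)[C@H](CC)OC(=O)CCC)C1=NNS(=O)(=O)c1ccc(C)cc1 | intermediate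
15 | 6-ethynyl oxane on the C10=C11 cyclohexene (ketone removed; C6 epimers) | CC1=C[C@H]([C@H]2OC(C#C)CC[C@@]2(C)OC(=O)[C@H](CC)OC(=O)CCC)[C@@H](C(=C)CO[Si](C)(C)C(C)(C)C)CC1 | intermediate
16 | 2,6-trans 6-acetyl oxane (C6 epimer of 17) | CC1=C[C@H]([C@H]2O[C@H](C(C)=O)CC[C@@]2(C)OC(=O)[C@H](CC)OC(=O)CCC)[C@@H](C(=C)CO[Si](C)(C)C(C)(C)C)CC1 | intermediate
17 | 2,6-cis 6-acetyl oxane (6R) on the C10=C11 cyclohexene with the 3-(silyloxy)prop-1-en-2-yl group at C14 | CC1=C[C@H]([C@H]2O[C@@H](C(C)=O)CC[C@@]2(C)OC(=O)[C@H](CC)OC(=O)CCC)[C@@H](C(=C)CO[Si](C)(C)C(C)(C)C)CC1 | intermediate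
18 | 17 with the side-chain alkene reduced; C14 carries (2R)-1-(tert-butyldimethylsilyloxy)propan-2-yl (15R) | CC1=C[C@H]([C@H]2O[C@@H](C(C)=O)CC[C@@]2(C)OC(=O)[C@H](CC)OC(=O)CCC)[C@@H]([C@@H](C)CO[Si](C)(C)C(C)(C)C)CC1 | intermediate
19 | β-hydroxy S-ethyl thioester; (7R) tertiary alcohol on the oxane C6 substituent | CC1=C[C@H]([C@H]2O[C@@H]([C@](C)(O)CC(=O)SCC)CC[C@@]2(C)OC(=O)[C@H](CC)OC(=O)CCC)[C@@H]([C@@H](C)CO[Si](C)(C)C(C)(C)C)CC1 | intermediate
20 | 7-O-triethylsilyl ether of 19 | CC1=C[C@H]([C@H]2O[C@@H]([C@](C)(O[Si](CC)(CC)CC)CC(=O)SCC)CC[C@@]2(C)OC(=O)[C@H](CC)OC(=O)CCC)[C@@H]([C@@H](C)CO[Si](C)(C)C(C)(C)C)CC1 | intermediate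
21 | C9 aldehyde from 20 | CC1=C[C@H]([C@H]2O[C@@H]([C@](C)(O[Si](CC)(CC)CC)CC=O)CC[C@@]2(C)OC(=O)[C@H](CC)OC(=O)CCC)[C@@H]([C@@H](C)CO[Si](C)(C)C(C)(C)C)CC1 | intermediate
22 | C9 aldoxime of 21 | CC1=C[C@H]([C@H]2O[C@@H]([C@](C)(O[Si](CC)(CC)CC)CC=NO)CC[C@@]2(C)OC(=O)[C@H](CC)OC(=O)CCC)[C@@H]([C@@H](C)CO[Si](C)(C)C(C)(C)C)CC1 | intermediate
23 | C9 nitrile oxide from 22 | CC1=C[C@H]([C@H]2O[C@@H]([C@](C)(O[Si](CC)(CC)CC)CC#[N+][O-])CC[C@@]2(C)OC(=O)[C@H](CC)OC(=O)CCC)[C@@H]([C@@H](C)CO[Si](C)(C)C(C)(C)C)CC1 | intermediate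
24 | isoxazoline; C9(=N)–C10 and O–C11 bonds, cis-fused to the cyclohexane, medium ring closed; 7-O-TES, 17-O-TBS | C[C@]12CC[C@H]([C@@H](C)CO[Si](C)(C)C(C)(C)C)[C@@H]3[C@H]1C(=NO2)C[C@@](C)(O[Si](CC)(CC)CC)[C@H]1CC[C@@](C)(OC(=O)[C@H](CC)OC(=O)CCC)[C@@H]3O1 | intermediate
25 | β-hydroxy ketone; C9 ketone, 11-hydroxy-11-methyl (OH cis to C9), 7-O-TES, 17-O-TBS | C[C@]1(O)CC[C@H]([C@@H](C)CO[Si](C)(C)C(C)(C)C)[C@@H]2[C@H]1C(=O)C[C@@](C)(O[Si](CC)(CC)CC)[C@H]1CC[C@@](C)(OC(=O)[C@H](CC)OC(=O)CCC)[C@@H]2O1 | intermediate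
26 | 7-O-triethylsilyl 17-O-tert-butyldimethylsilyl ether of 27 | C=C1CC[C@H]([C@@H](C)CO[Si](C)(C)C(C)(C)C)[C@@H]2[C@H]1C(=O)C[C@@](C)(O[Si](CC)(CC)CC)[C@H]1CC[C@@](C)(OC(=O)[C@H](CC)OC(=O)CCC)[C@@H]2O1 | intermediate
27 | CNP0291223.2; (1R,2R,3R,6R,7R,10R,14R,15R)-2,6-epoxy-7,17-dihydroxy-9-oxocladiell-11(20)-en-3-yl (2S)-2-(butanoyloxy)butanoate | C=C1CC[C@H]([C@@H](C)CO)[C@@H]2[C@H]1C(=O)C[C@@](C)(O)[C@H]1CC[C@@](C)(OC(=O)[C@H](CC)OC(=O)CCC)[C@@H]2O1 | target

**Step count and risks**

Total step count: 18. Longest linear sequence: 16 steps (1 → 2 → 5 → 6 → 11 → 13 → 15 → 17 → 18 → 19 → 20 → 21 → 22 → 24 → 25 → 26 → 27). The carvone branch (7 → 9) has 2 steps before it joins.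

The three steps most likely to fail:

- Step 15. The cycloaddition closes an eight-membered ring onto an unactivated trisubstituted alkene, the oxane has to reach its 2,6-diaxial form, and furoxan dimerisation competes; the facial outcome at C10 is also only argued, not proven. The fallback sets out from aldehyde 21: Me2AlCl (CH2Cl2, −78 → 0 °C) promotes an intramolecular carbonyl-ene reaction of the aldehyde with the methyl-bearing C10=C11 alkene, which forms C9–C10 and the exocyclic alkene in one operation and gives the homoallylic alcohol F1. Dess–Martin periodinane then oxidises the C9 carbinol and the route is rejoined at 26, so steps 14 to 17 drop out.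

- Step 10. The C15 configuration rests on acyclic 1,2-induction with a non-directed catalyst, so the ratio may be modest. The fallback sets out from 17: HF·pyridine removes the silyl group to give the allylic alcohol F2. Hydrogenation with [Rh(nbd)(dppb)]BF4 (H2, 50 atm, CH2Cl2) then runs through a rhodium–hydroxyl–alkene chelate, which is expected to raise selectivity for the same face and gives the saturated alcohol F3. Silylation (TBSCl, imidazole) comes back to the route at 18.

- Step 17. If elimination runs through the C9 enolate instead of the antiperiplanar methyl hydrogen, the conjugated tetrasubstituted enone forms. The fallback sets out from 25 and makes that isomer on purpose (MsCl, Et3N, then DBU), giving the conjugated enone F4. Photochemical deconjugation (300 nm, MeCN, 1,2-dimethylimidazole) then transfers a hydrogen from the methyl group cis to the acyl group to the carbonyl oxygen, and the dienol is reprotonated at C10 from the face away from C2. This comes back to the route at 26.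

**Further compounds**

F1 | step 15 | homoallylic alcohol; 26 with C9 as a secondary carbinol (C9 configuration open) | C=C1CC[C@H]([C@@H](C)CO[Si](C)(C)C(C)(C)C)[C@@H]2[C@H]1C(O)C[C@@](C)(O[Si](CC)(CC)CC)[C@H]1CC[C@@](C)(OC(=O)[C@H](CC)OC(=O)CCC)[C@@H]2O1
F2 | step 10 | allylic alcohol; 17 without the silyl group | CC1=C[C@H]([C@H]2O[C@@H](C(C)=O)CC[C@@]2(C)OC(=O)[C@H](CC)OC(=O)CCC)[C@@H](C(=C)CO)CC1
F3 | step 10 | saturated (15R) alcohol; 18 without the silyl group | CC1=C[C@H]([C@H]2O[C@@H](C(C)=O)CC[C@@]2(C)OC(=O)[C@H](CC)OC(=O)CCC)[C@@H]([C@@H](C)CO)CC1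
F4 | step 17 | conjugated enone; C10=C11 isomer of 26 | CC1=C(C(=O)C[C@@](C)(O[Si](CC)(CC)CC)[C@H]2CC[C@@](C)(OC(=O)[C@H](CC)OC(=O)CCC)[C@@H]3O2)[C@H]3[C@@H]([C@@H](C)CO[Si](C)(C)C(C)(C)C)CC1
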